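**Plan**

1. Retrosynthesis: the C4 carbonyl oxygen is taken off first (quinone 20 to phenol 19). The ring of 19 is then cut at C2–C3 and C5–C6 into a C2–C1–C6 piece (β-keto ester 13, already carrying OMe and the whole C30 chain) and a C3–C4–C5 piece (but-2-ynal 15). The chain is cut at C6–C1′ (enolate alkylation) and at C8′–C9′ (sulfone coupling, C10 + C20).
2. Enabling feature: in the quinone ring each C=C bond lies between the two carbonyl carbons, so the six ring atoms are two C–C(O)–C triads. C1 with its α-carbons C2 and C6 is a ketone bis-nucleophile, C3 and C5 are the two electrophilic ends of an ynal, and C4 can be carried as CH because it is the only free position para to the C1 oxygen.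
3. Forward: a geranyl (C10) and a geranylgeranyl (C20) piece give all-E hexaprenol 10 and bromide 11; C-alkylation of methyl 4-methoxyacetoacetate gives 13; one pot (Michael addition, aldol condensation, expulsion of the ester) closes the only ring with all four substituents in place; aerobic para-oxidation gives the quinone.
4. Helper group: the methyl ester makes C6 the only acidic carbon for the alkylation and for the Michael step, and it leaves as dimethyl carbonate in the ring-forming step itself.
5. Stereochemistry: the target has no stereocentre. Its five E olefins are bought with geranyl acetate and geranylgeraniol; the E sense at C6′ is fixed when SeO2 attacks the (E)-methyl group; no later step touches an olefin. Stereocentres in 7–9, 13 and 16–18 are transient.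

Key step: step 10

Remark: "hexaprenyl" stands for (2E,6E,10E,14E,18E)-3,7,11,15,19,23-hexamethyltetracosa-2,6,10,14,18,22-hexaen-1-yl. Ring atoms are numbered C1(=O), C2(OMe), C3(H), C4(=O), C5(CH3), C6(hexaprenyl). Intermediates with a stereocentre are racemates or diastereomer mixtures, which is without consequence.

**Route**

Step 1
Reactants: 1 geranyl acetate, (2E)-3,7-dimethylocta-2,6-dien-1-yl acetate
Product: 2 (2E,6E)-8-hydroxy-3,7-dimethylocta-2,6-dien-1-yl acetate
Conditions: SeO2 (0.1 equiv), t-BuOOH (70% aq., 3 equiv), salicylic acid (0.1 equiv), CH2Cl2, rt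
Reagents that add atoms: tert-butyl hydroperoxide, CC(C)(C)OO; selenium dioxide, O=[Se]=O (catalytic carrier of the oxygen atom)
Why: Catalytic SeO2 allylic oxidation (ene reaction, then [2,3]-sigmatropic shift) should hydroxylate the (E)-methyl group of the electron-rich 6,7-olefin, the 2,3-olefin being deactivated by the allylic acetate, so that the oxidised carbon becomes the E-configured chain end.

Step 2
Reactants: 2 (2E,6E)-8-hydroxy-3,7-dimethylocta-2,6-dien-1-yl acetate
Product: 3 (2E,6E)-8-bromo-3,7-dimethylocta-2,6-dien-1-yl acetate
Conditions: CBr4, PPh3, CH2Cl2, 0 °C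
Reagents that add atoms: carbon tetrabromide, BrC(Br)(Br)Br
Why: The Appel reaction converts the primary allylic alcohol into the bromide by SN2 displacement of the alkoxyphosphonium ion under neutral conditions, which should leave the acetate and both olefin geometries untouched.

Step 3
Reactants: 4 (2E,6E,10E)-geranylgeraniol, (2E,6E,10E)-3,7,11,15-tetramethylhexadeca-2,6,10,14-tetraen-1-ol
Product: 5 (2E,6E,10E)-geranylgeranyl bromide
Conditions: PBr3 (0.4 equiv), pyridine (cat.), Et2O, −10 to 0 °C
Reagents that add atoms: phosphorus tribromide, BrP(Br)Br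
Why: Bromination of a primary allylic alcohol with PBr3 at low temperature proceeds by SN2 attack of bromide on the phosphite ester and should keep the E geometry of the 2,3-olefin.

Step 4
Reactants: 5 (2E,6E,10E)-geranylgeranyl bromide
Product: 6 geranylgeranyl phenyl sulfone, {[(2E,6E,10E)-3,7,11,15-tetramethylhexadeca-2,6,10,14-tetraen-1-yl]sulfonyl}benzene
Conditions: PhSO2Na, DMF, rt
Reagents that add atoms: sodium benzenesulfinate, [Na+].[O-]S(=O)c1ccccc1
Why: The ambident sulfinate anion is alkylated at sulfur by SN2 displacement at the primary allylic bromide in a dipolar aprotic solvent, giving the allylic sulfone.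

Step 5
Reactants: 6 geranylgeranyl phenyl sulfone; 3 (2E,6E)-8-bromo-3,7-dimethylocta-2,6-dien-1-yl acetate
Product: 8 (2E,6E,10E,14E,18E)-3,7,11,15,19,23-hexamethyl-9-(phenylsulfonyl)tetracosa-2,6,10,14,18,22-hexaen-1-yl acetate (racemic at C9), via lithiated sulfone 7 (not isolated)
Conditions: n-BuLi (1.0 equiv), THF, −78 °C; then 3, THF, −78 to −40 °C
Reagents that add atoms: none
Why: In this sulfone-anion allyl–allyl coupling the sulfonyl-stabilised allyl anion reacts at its α-carbon with the primary allylic bromide by SN2, which at −78 °C should be much faster than attack on the distant acetate; the new stereocentre is racemic and is removed in step 6.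

Step 6
Reactants: 8 C30 sulfonyl acetate
Product: 10 all-E hexaprenol, (2E,6E,10E,14E,18E)-3,7,11,15,19,23-hexamethyltetracosa-2,6,10,14,18,22-hexaen-1-ol, via lithium alkoxide 9 (not isolated)
Conditions: LiBHEt3 (2.5 equiv), THF, 0 °C; then PdCl2(dppp) (5 mol %; dppp = 1,3-bis(diphenylphosphino)propane), LiBHEt3 (2 equiv), 0 °C to rt
Reagents that add atoms: none
Why: The hydride first cleaves the acetate to the alkoxide, so no allylic ester is left for palladium to ionise; zerovalent palladium formed in the flask then ionises the allylic sulfone to a π-allyl complex that takes hydride at the less substituted terminus, so the trisubstituted E olefin stays in place (palladium-catalysed reductive desulfonylation).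

Step 7
Reactants: 10 all-E hexaprenol
Product: 11 all-E hexaprenyl bromide, (2E,6E,10E,14E,18E)-1-bromo-3,7,11,15,19,23-hexamethyltetracosa-2,6,10,14,18,22-hexaene
Conditions: PBr3 (0.4 equiv), pyridine (cat.), Et2O, −10 to 0 °C; used crude at once
Reagents that add atoms: phosphorus tribromide, BrP(Br)Br
Why: The same PBr3 bromination of a primary allylic alcohol as in step 3 should give the primary E bromide, which is used without storage.

Step 8
Reactants: 12 methyl 4-methoxy-3-oxobutanoate (1.3 equiv); 11 all-E hexaprenyl bromide
Product: 13 methyl (4E,8E,12E,16E,20E)-2-(methoxyacetyl)-5,9,13,17,21,25-hexamethylhexacosa-4,8,12,16,20,24-hexaenoate (racemic)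
Conditions: K2CO3, acetone, rt to reflux
Reagents that add atoms: none
Why: In this acetoacetic ester alkylation the soft potassium enolate of the β-keto ester is alkylated at its central carbon by SN2 displacement at the primary allylic bromide, which should retain the E geometry; the excess of 12 suppresses double alkylation.

Step 9
Reactants: 14 but-2-yn-1-ol
Product: 15 but-2-ynal
Conditions: activated MnO2 (excess), CH2Cl2, rt; filtered through Celite, kept as a cold solution and used the same day
Reagents that add atoms: none
Why: Activated MnO2 oxidises the propargylic alcohol to the ynal under neutral heterogeneous conditions without over-oxidation, and the volatile, polymerisable aldehyde is never concentrated to dryness.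

Step 10
Reactants: 13 alkylated β-keto ester; 15 but-2-ynal (1.5 equiv)
Product: 19 2-methoxy-5-methyl-6-hexaprenylphenol, via Z-enal Michael adduct 16 (not isolated), via cyclic aldol 17 (not isolated), via cyclohexadienone ester 18 (not isolated)
Conditions: Cs2CO3 (0.3 equiv), THF–DMF, 0 °C to rt, argon; then NaOMe (1.5 equiv), MeOH, 0 °C to rt; aq. NH4Cl
Reagents that add atoms: none
Why: Proposed new method: the cesium enolate of 13, formed at the only doubly activated carbon (C6), should add in a Michael fashion to C5 of ynal 15 (bond C5–C6), and anti-protonation of the allenolate places the formyl group cis to the new quaternary carbon (Z-enal 16; any E isomer can equilibrate through its dienolate). The ketone of 16 can enolise only towards the methoxy-bearing C2, which closes the ring by a 6-(enolendo)-exo-trig aldol addition to the aldehyde (bond C2–C3, 17) and loses water by E1cB to dienone 18. Methoxide then adds to the ester carbonyl of 18 and the tetrahedral intermediate expels the ring as an aromatic phenoxide (retro-Claisen fragmentation with loss of dimethyl carbonate), so the ester that activated and directed the annulation is shed in the same flask. The closest known reaction types are the base-mediated Michael–aldol [3+3] benzannulation of acetonedicarboxylates with ynals and ynones and the nucleophilic de-acylation of 6-acylcyclohexa-2,4-dienones; their union on a 2-alkylated β-keto ester, with the ester as a traceless group, is the new element. The quaternary centre and the carbinol centres of 16–18 are formed without control and all become sp2 ring carbons, so no stereochemical issue survives. The step needs regioselectivity, secured because only C6 is acidic enough for the Michael step and the only six-membered aldol open to 16 joins C2 to the aldehyde (the alternatives are four-membered), and chemoselectivity of methoxide, secured because only attack at the ester leads to an irreversible aromatising fragmentation while addition to the ring ketone is reversible.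

Step 11
Reactants: 19 2-methoxy-5-methyl-6-hexaprenylphenol
Product: 20 2-methoxy-5-methyl-6-hexaprenyl-1,4-benzoquinone (the target; also named 6-methoxy-3-methyl-2-hexaprenyl-1,4-benzoquinone)
Conditions: Co(salen) (10 mol %, divalent cobalt; salen = N,N′-ethylenebis(salicylideneiminato)), O2 (1 atm), DMF, rt
Reagents that add atoms: dioxygen, O=O
Why: In this Co(salen)-catalysed aerobic oxidation of a phenol to the para-quinone the cobalt–superoxo species abstracts the phenolic hydrogen and the phenoxyl radical is oxygenated at C4, the only free position ortho or para to oxygen (C2 and C6 are blocked), while the isolated trisubstituted olefins should not react at rt.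

**Compound list**

1 | geranyl acetate, (2E)-3,7-dimethylocta-2,6-dien-1-yl acetate | CC(=O)OC/C=C(\C)CCC=C(C)C | starting material
2 | (2E,6E)-8-hydroxy-3,7-dimethylocta-2,6-dien-1-yl acetate | CC(=O)OC/C=C(\C)CC/C=C(\C)CO | intermediate
3 | (2E,6E)-8-bromo-3,7-dimethylocta-2,6-dien-1-yl acetate | CC(=O)OC/C=C(\C)CC/C=C(\C)CBr | intermediate
4 | (2E,6E,10E)-geranylgeraniol | OC/C=C(\C)CC/C=C(\C)CC/C=C(\C)CCC=C(C)C | starting material
5 | (2E,6E,10E)-geranylgeranyl bromide | BrC/C=C(\C)CC/C=C(\C)CC/C=C(\C)CCC=C(C)C | intermediate
6 | geranylgeranyl phenyl sulfone | O=S(=O)(C/C=C(\C)CC/C=C(\C)CC/C=C(\C)CCC=C(C)C)c1ccccc1 | intermediate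
7 | α-lithiated geranylgeranyl phenyl sulfone (not isolated) | [Li]C(/C=C(\C)CC/C=C(\C)CC/C=C(\C)CCC=C(C)C)S(=O)(=O)c1ccccc1 | intermediate
8 | (2E,6E,10E,14E,18E)-3,7,11,15,19,23-hexamethyl-9-(phenylsulfonyl)tetracosa-2,6,10,14,18,22-hexaen-1-yl acetate, racemic at C9 | CC(=O)OC/C=C(\C)CC/C=C(\C)CC(/C=C(\C)CC/C=C(\C)CC/C=C(\C)CCC=C(C)C)S(=O)(=O)c1ccccc1 | intermediate
9 | lithium alkoxide of (2E,6E,10E,14E,18E)-3,7,11,15,19,23-hexamethyl-9-(phenylsulfonyl)tetracosa-2,6,10,14,18,22-hexaen-1-ol, racemic (not isolated) | [Li]OC/C=C(\C)CC/C=C(\C)CC(/C=C(\C)CC/C=C(\C)CC/C=C(\C)CCC=C(C)C)S(=O)(=O)c1ccccc1 | intermediate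
10 | all-E hexaprenol, (2E,6E,10E,14E,18E)-3,7,11,15,19,23-hexamethyltetracosa-2,6,10,14,18,22-hexaen-1-ol | OC/C=C(\C)CC/C=C(\C)CC/C=C(\C)CC/C=C(\C)CC/C=C(\C)CCC=C(C)C | intermediate
11 | all-E hexaprenyl bromide | BrC/C=C(\C)CC/C=C(\C)CC/C=C(\C)CC/C=C(\C)CC/C=C(\C)CCC=C(C)C | intermediate
12 | methyl 4-methoxy-3-oxobutanoate | COCC(=O)CC(=O)OC | starting material
13 | methyl (4E,8E,12E,16E,20E)-2-(methoxyacetyl)-5,9,13,17,21,25-hexamethylhexacosa-4,8,12,16,20,24-hexaenoate, racemic | COCC(=O)C(C/C=C(\C)CC/C=C(\C)CC/C=C(\C)CC/C=C(\C)CC/C=C(\C)CCC=C(C)C)C(=O)OC | intermediate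
14 | but-2-yn-1-ol | CC#CCO | starting material
15 | but-2-ynal | CC#CC=O | intermediate
16 | methyl (3Z)-2-hexaprenyl-2-(methoxyacetyl)-3-methyl-5-oxopent-3-enoate, racemic (not isolated) | COCC(=O)C(C/C=C(\C)CC/C=C(\C)CC/C=C(\C)CC/C=C(\C)CC/C=C(\C)CCC=C(C)C)(C(=O)OC)/C(C)=C\C=O | intermediate
17 | methyl 1-hexaprenyl-4-hydroxy-3-methoxy-6-methyl-2-oxocyclohex-5-ene-1-carboxylate, diastereomer mixture (not isolated) | COC(=O)C1(C/C=C(\C)CC/C=C(\C)CC/C=C(\C)CC/C=C(\C)CC/C=C(\C)CCC=C(C)C)C(=O)C(OC)C(O)C=C1C | intermediate
18 | methyl 1-hexaprenyl-3-methoxy-6-methyl-2-oxocyclohexa-3,5-diene-1-carboxylate, racemic (not isolated) | COC(=O)C1(C/C=C(\C)CC/C=C(\C)CC/C=C(\C)CC/C=C(\C)CC/C=C(\C)CCC=C(C)C)C(=O)C(OC)=CC=C1C | intermediate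
19 | 2-methoxy-5-methyl-6-hexaprenylphenol | COc1ccc(C)c(C/C=C(\C)CC/C=C(\C)CC/C=C(\C)CC/C=C(\C)CC/C=C(\C)CCC=C(C)C)c1O | intermediate
20 | 2-methoxy-5-methyl-6-hexaprenyl-1,4-benzoquinone | COC1=CC(=O)C(C)=C(C/C=C(\C)CC/C=C(\C)CC/C=C(\C)CC/C=C(\C)CC/C=C(\C)CCC=C(C)C)C1=O | target

**Count and risks**

Total steps: 11. Longest linear sequence: 8 steps (1, 2, 5, 6, 7, 8, 10, 11; the branch 3, 4, 5, 6, 7, 8, 10, 11 is equally long).

Steps most likely to fail:

Step 10. The hindered tertiary enolate may add too slowly to the β-methyl ynal or add to its carbonyl group, the ynal may oligomerise under base, and the open-chain adduct may suffer retro-Claisen cleavage before it cyclises. The fallback sets out from bromide 11 and comes back at phenol 19. Commercial 2-methoxy-5-methylphenol would be deprotonated with NaH in toluene to sodium 2-methoxy-5-methylphenoxide F1, and the suspension stirred with 11 at rt. In the non-polar medium the contact ion pair is alkylated at carbon, and the only free ortho position is C6, so 19 should form directly by the known ortho-C-allylation of phenoxides; the O-allyl ether and the para isomer would be separated. This route gives up the ring construction and attaches the chain to a bought arene.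

Step 11. The phenoxyl radical may dimerise instead of being oxygenated, and the cobalt–dioxygen system may start autoxidation at the allylic positions of the chain. The fallback sets out from 19 and ends at 20. Phenol 19 in aqueous NaOH–THF at 0 °C would be coupled at its free para position with 4-diazoniobenzenesulfonate F2 (made from sulfanilic acid, NaNO2 and HCl) to give 4-[(E)-(4-hydroxy-5-methoxy-2-methyl-3-hexaprenylphenyl)diazenyl]benzenesulfonic acid F3. Reduction with Na2S2O4 in warm aqueous ethanol would give 4-amino-2-methoxy-5-methyl-6-hexaprenylphenol F4. Two-phase oxidation with aqueous FeCl3 (trivalent iron) and ether would give the quinone monoimine F5, which is hydrolysed in the same flask to 20. The C4 oxygen thus arrives by a nitrogen route, without dioxygen.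

Step 7. Allylic transposition to the tertiary bromide, partial loss of E geometry at the 2,3-olefin and decomposition of the labile C30 bromide on concentration may lower the quality of the electrophile. The fallback sets out from hexaprenol 10 and comes back at 13. Alcohol 10 would be acylated with methyl chloroformate and pyridine to hexaprenyl methyl carbonate F6. With Pd(PPh3)4 (zerovalent palladium, catalytic) and 12 in THF at rt, F6 should give 13 by a Tsuji–Trost allylation: ionisation gives the syn π-allyl complex, CO2 is lost, the methoxide set free deprotonates 12, and the soft enolate attacks the unsubstituted allyl terminus with retention of the E geometry. No allylic halide is handled.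

**Further compounds**

F1 | step 10 | sodium 2-methoxy-5-methylphenoxide | [Na+].[O-]c1cc(C)ccc1OC
F2 | step 11 | 4-diazoniobenzenesulfonate | [O-]S(=O)(=O)c1ccc(cc1)[N+]#N
F3 | step 11 | 4-[(E)-(4-hydroxy-5-methoxy-2-methyl-3-hexaprenylphenyl)diazenyl]benzenesulfonic acid | COc1cc(/N=N/c2ccc(cc2)S(=O)(=O)O)c(C)c(C/C=C(\C)CC/C=C(\C)CC/C=C(\C)CC/C=C(\C)CC/C=C(\C)CCC=C(C)C)c1O
F4 | step 11 | 4-amino-2-methoxy-5-methyl-6-hexaprenylphenol | COc1cc(N)c(C)c(C/C=C(\C)CC/C=C(\C)CC/C=C(\C)CC/C=C(\C)CC/C=C(\C)CCC=C(C)C)c1O
F5 | step 11 | 4-imino-2-methoxy-5-methyl-6-hexaprenylcyclohexa-2,5-dien-1-one | COC1=CC(=N)C(C)=C(C/C=C(\C)CC/C=C(\C)CC/C=C(\C)CC/C=C(\C)CC/C=C(\C)CCC=C(C)C)C1=O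
F6 | step 7 | hexaprenyl methyl carbonate | COC(=O)OC/C=C(\C)CC/C=C(\C)CC/C=C(\C)CC/C=C(\C)CC/C=C(\C)CCC=C(C)C
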